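## Retrosynthetic overview

1. Curlignan comes from its C3 N-acyl bornanesultam analogue. The CH2OH group is the reduced acyl-sultam carbonyl, and the aryl CO2Me is already in place and left untouched.
2. The dihydrofuran is the only ring formed, and it is made in one flask. The C3–C3a bond forms first, by an 8–5' oxidative radical hetero-coupling of an N-feruloylsultam with methyl vanillate. The O1–C2 bond forms second, when the new phenol closes onto the p-quinone methide.
3. The sultam fixes the face of C8 (which becomes C3). Ring closure anti to the acyl group relays this to C2, giving the trans product.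
4. The N-feruloylsultam comes from ferulic acid and (1R)-(+)-2,10-camphorsultam. The C6–C1 ester half is bought as methyl vanillate, so no side-chain degradation is needed.

Assumption: the radical coupling follows the usual topicity of N-enoylbornanesultams (C-alpha Re face open for the (2R)-sultam, Si face open for the (2S)-sultam). If experiment shows the opposite sense, the equally available (1S)-(−)-sultam replaces 2 and nothing else changes.

## Route

Step 1
Reactants: 1 (E)-ferulic acid; 2 (1R)-(+)-2,10-camphorsultam [(2S)-bornane-10,2-sultam]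
Product: 6 (2S)-N-[(E)-feruloyl]bornane-10,2-sultam, via bis(trimethylsilyl) ferulate 3 (not isolated), via O-trimethylsilylferuloyl chloride 4 (not isolated), via O-trimethylsilyl feruloylsultam 5 (not isolated)
Conditions: HMDS (1.5 equiv), THF, 65 °C, 2 h, evaporate; (COCl)2 (1.1 equiv), DMF (cat.), CH2Cl2, 0 °C to rt, evaporate; 2 (1.0 equiv), Et3N (1.5 equiv), DMAP (0.1 equiv), CH2Cl2, 0 °C to rt; 1 M aq HCl/THF, rt, 15 min (expected about 70 %)
Reagents that add atoms: hexamethyldisilazane C[Si](C)(C)N[Si](C)(C)C (Me3Si groups of 3, 4 and 5 only, gone in 6); oxalyl chloride O=C(Cl)C(=O)Cl (Cl of 4 only, gone in 6)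
Why: This is a DMAP-catalysed N-acylation of the sultam by an acid chloride under transient O-silyl protection, in which the silyl ester becomes the acid chloride under neutral conditions so the masked phenol never competes as a nucleophile, the aryl silyl ether falls off in the acidic work-up, and no stereocentre is formed while the (E)-alkene and the sultam centres stay untouched.

Step 2
Reactants: 6 (2S)-N-[(E)-feruloyl]bornane-10,2-sultam; 7 methyl vanillate (methyl 4-hydroxy-3-methoxybenzoate)
Product: 12 methyl (2S,3S)-2-(4-hydroxy-3-methoxyphenyl)-7-methoxy-3-{[(2S)-bornane-10,2-sultam-N-yl]carbonyl}-2,3-dihydrobenzofuran-5-carboxylate, via feruloylsultam phenoxyl radical 8 (not isolated), via methyl vanillate phenoxyl radical 9 (not isolated), via coupled dienone quinone methide 10 (not isolated), via rearomatised phenol quinone methide 11 (not isolated)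
Conditions: 7 (8 equiv), Ag2O (2.5 equiv), MeCN, rt, dark, N2; 6 (0.05 M in MeCN) by syringe pump over 10 h; filter through Celite as soon as 6 is consumed; SiO2 (excess 7 recovered), then recrystallise from EtOH to a single diastereomer (expected 25–35 %, about 9:1 facial selectivity before purification)
Reagents that add atoms: none
Why: Proposed new method: this is a biomimetic 8–5' oxidative radical hetero-coupling (phenol oxidative coupling followed by a 5-exo-trig oxa-1,6-addition to a p-quinone methide) in which Ag2O abstracts the phenolic hydrogen of both similarly electron-poor guaiacols, slow addition of 6 into a large excess of 7 keeps radical 8 dilute among radicals 9 so that C8 of 8 bonds to the only free ortho carbon (C5) of 9 rather than to a second 8, dienone 10 tautomerises to phenol 11 and its OH closes onto the quinone methide carbon; the (2S)-sultam, with C=O anti to SO2 and the enoyl unit s-cis, screens the C8 Re face so the C–C bond forms on the Si face (3S in 12), and ring closure anti to the bulky acyl group sets the trans (2S) centre; the closest known reaction types are the Ag2O dehydrodimerisation of ferulates, N-feruloylsultams included, and the end-wise cross-coupling of monolignols with guaiacyl phenols under slow monomer addition; the minor (2R,3R) diastereomer is removed because the auxiliary makes it a separable diastereomer.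

Step 3
Reactants: 12 methyl (2S,3S)-2-(4-hydroxy-3-methoxyphenyl)-7-methoxy-3-{[(2S)-bornane-10,2-sultam-N-yl]carbonyl}-2,3-dihydrobenzofuran-5-carboxylate
Product: 14 curlignan, via C3 carbaldehyde 13 (not isolated)
Conditions: NaBH4 (4 equiv), THF/H2O 4:1, 0 °C to rt, 2–4 h; sat. aq NH4Cl; SiO2 (sultam recovered; expected about 80 %)
Reagents that add atoms: none
Why: This is a chemoselective borohydride reduction of an activated N-acylsulfonamide (reductive auxiliary cleavage) in which hydride adds to the sulfonyl-activated carbonyl, the sultam anion leaves and aldehyde 13 is reduced at once, the electron-rich methyl benzoate is inert to NaBH4, and no bond to C2 or C3 is broken so both centres are retained, the C3 descriptor changing from S to R only through the CIP priorities.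

## Compound list

1 | (E)-ferulic acid, (E)-3-(4-hydroxy-3-methoxyphenyl)prop-2-enoic acid | COc1cc(/C=C/C(=O)O)ccc1O | starting material
2 | (1R)-(+)-2,10-camphorsultam, (2S)-bornane-10,2-sultam, (3aR,6S,7aS) | N1[C@H]2C[C@@H]3CC[C@@]2(CS1(=O)=O)C3(C)C | starting material
3 | trimethylsilyl (E)-3-[3-methoxy-4-(trimethylsilyloxy)phenyl]prop-2-enoate | COc1cc(/C=C/C(=O)O[Si](C)(C)C)ccc1O[Si](C)(C)C | intermediate (not isolated)
4 | (E)-3-[3-methoxy-4-(trimethylsilyloxy)phenyl]prop-2-enoyl chloride | COc1cc(/C=C/C(=O)Cl)ccc1O[Si](C)(C)C | intermediate (not isolated)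
5 | (2S)-N-[(E)-4-O-trimethylsilylferuloyl]bornane-10,2-sultam | COc1cc(/C=C/C(=O)N2[C@H]3C[C@@H]4CC[C@@]3(CS2(=O)=O)C4(C)C)ccc1O[Si](C)(C)C | intermediate (not isolated)
6 | (2S)-N-[(E)-feruloyl]bornane-10,2-sultam (free phenol) | COc1cc(/C=C/C(=O)N2[C@H]3C[C@@H]4CC[C@@]3(CS2(=O)=O)C4(C)C)ccc1O | intermediate
7 | methyl vanillate, methyl 4-hydroxy-3-methoxybenzoate | COC(=O)c1ccc(O)c(OC)c1 | starting material
8 | phenoxyl radical of 6 (spin shared between O4, C5, C1 and C8) | COc1cc(/C=C/C(=O)N2[C@H]3C[C@@H]4CC[C@@]3(CS2(=O)=O)C4(C)C)ccc1[O] | intermediate (not isolated)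
9 | phenoxyl radical of 7 (spin shared between O4, C5, C1 and C3) | COC(=O)c1ccc([O])c(OC)c1 | intermediate (not isolated)
10 | first C8–C5' adduct: vanillate half is a cyclohexa-2,4-dienone (its sp3 C5' is undefined and lost on tautomerisation), feruloyl half is a p-quinone methide (exocyclic C=C geometry undefined), C8 configured as C3 of 12 | COC(=O)C1=CC([C@H](C(=O)N2[C@H]3C[C@@H]4CC[C@@]3(CS2(=O)=O)C4(C)C)C=C2C=CC(=O)C(OC)=C2)C(=O)C(OC)=C1 | intermediate (not isolated)
11 | rearomatised adduct: methyl 4-hydroxy-3-methoxybenzoate bearing at C5 the (R)-CH(CO-sultam)–CH= p-quinone methide unit | COC(=O)c1cc(OC)c(O)c(c1)[C@H](C(=O)N2[C@H]3C[C@@H]4CC[C@@]3(CS2(=O)=O)C4(C)C)C=C1C=CC(=O)C(OC)=C1 | intermediate (not isolated)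
12 | methyl (2S,3S)-2-(4-hydroxy-3-methoxyphenyl)-7-methoxy-3-{[(2S)-bornane-10,2-sultam-N-yl]carbonyl}-2,3-dihydrobenzofuran-5-carboxylate (2,3-trans) | COC(=O)c1cc(OC)c2c(c1)[C@H](C(=O)N3[C@H]4C[C@@H]5CC[C@@]4(CS3(=O)=O)C5(C)C)[C@@H](c1ccc(O)c(OC)c1)O2 | intermediate
13 | methyl (2S,3S)-3-formyl-2-(4-hydroxy-3-methoxyphenyl)-7-methoxy-2,3-dihydrobenzofuran-5-carboxylate (2,3-trans) | COC(=O)c1cc(OC)c2c(c1)[C@H](C=O)[C@@H](c1ccc(O)c(OC)c1)O2 | intermediate (not isolated)
14 | curlignan, methyl (2S,3R)-2-(4-hydroxy-3-methoxyphenyl)-3-(hydroxymethyl)-7-methoxy-2,3-dihydrobenzofuran-5-carboxylate (2,3-trans) | COC(=O)c1cc(OC)c2c(c1)[C@H](CO)[C@@H](c1ccc(O)c(OC)c1)O2 | target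

## Step count and risks

Total step count: 3. Longest linear sequence: 3 (1 to 6 to 12 to 14).

**Most likely to fail: step 2.**
- Radical 8 may prefer a second 8 and give the homodimer.
- 8–O–4' coupling may compete with 8–5' coupling.
- The more easily oxidised guaiacyl phenol of product 12 may be drawn into further coupling.

The fallback sets out from 6 and comes back at 12. It keeps the same biomimetic ring formation but gives up the hetero-coupling. Compound 6 is dimerised on purpose with Ag2O in CH2Cl2 at rt, the established reaction type, to the (2S,3S)-trans bis-sultam dehydrodimer F1. Its cinnamoyl C=C is cut by ozonolysis (one equivalent of O3, CH2Cl2/MeOH, −78 °C, then Me2S) to the 5-formyl dihydrobenzofuran acylsultam F2. Pinnick oxidation (NaClO2, NaH2PO4, 2-methyl-2-butene, t-BuOH/H2O) gives the 5-carboxylic acid F3. Esterification of the acid alone with Me3SiCHN2 in toluene/MeOH at 0 °C delivers 12.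

**Second: step 3.**
- The hindered acyl carbonyl may react sluggishly with NaBH4.
- A stronger hydride would begin to touch the aryl ester.
- The acidic C3–H of 12 and 13 allows base-induced opening of the dihydrofuran by loss of the aryloxide.

The fallback sets out from 12 and comes back at 14. It separates auxiliary removal from reduction. LiOH/H2O2 in THF/H2O at 0 °C cleaves the sultam to the (2S,3S)-3-carboxylic acid F4. BH3·THF at 0 °C then reduces the free acid but not the methyl benzoate, giving 14.

**Third: step 1.**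
- The telescoped sequence may leak free phenol and give aryl ester oligomers.
- Acid chloride 4 may also be lost on handling.

The fallback sets out from 2 and comes back at 6. It builds the cinnamoyl C–C bond instead of the C–N bond. Sultam 2 is acylated with acryloyl chloride (NaH, toluene, 0 °C to rt) to (2S)-N-acryloylbornane-10,2-sultam F5. A Mizoroki–Heck reaction with commercial 4-iodo-2-methoxyphenol (Pd(OAc)2, P(o-tol)3, Et3N, MeCN, 80 °C) tolerates the free phenol and gives 6 as the (E)-isomer.

## Further compounds

F1 | step 2 | (2S,3S)-trans-2-(4-hydroxy-3-methoxyphenyl)-7-methoxy-2,3-dihydrobenzofuran bearing the (2S)-bornane-10,2-sultam-N-carbonyl group at C3 and the (E)-3-oxo-3-[(2S)-bornane-10,2-sultam-N-yl]prop-1-enyl group at C5 | O=C(/C=C/c1cc(OC)c2c(c1)[C@H](C(=O)N3[C@H]4C[C@@H]5CC[C@@]4(CS3(=O)=O)C5(C)C)[C@@H](c1ccc(O)c(OC)c1)O2)N1[C@H]2C[C@@H]3CC[C@@]2(CS1(=O)=O)C3(C)C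
F2 | step 2 | (2S,3S)-2-(4-hydroxy-3-methoxyphenyl)-7-methoxy-3-{[(2S)-bornane-10,2-sultam-N-yl]carbonyl}-2,3-dihydrobenzofuran-5-carbaldehyde | O=Cc1cc(OC)c2c(c1)[C@H](C(=O)N3[C@H]4C[C@@H]5CC[C@@]4(CS3(=O)=O)C5(C)C)[C@@H](c1ccc(O)c(OC)c1)O2
F3 | step 2 | (2S,3S)-2-(4-hydroxy-3-methoxyphenyl)-7-methoxy-3-{[(2S)-bornane-10,2-sultam-N-yl]carbonyl}-2,3-dihydrobenzofuran-5-carboxylic acid | OC(=O)c1cc(OC)c2c(c1)[C@H](C(=O)N3[C@H]4C[C@@H]5CC[C@@]4(CS3(=O)=O)C5(C)C)[C@@H](c1ccc(O)c(OC)c1)O2
F4 | step 3 | (2S,3S)-2-(4-hydroxy-3-methoxyphenyl)-7-methoxy-5-(methoxycarbonyl)-2,3-dihydrobenzofuran-3-carboxylic acid | COC(=O)c1cc(OC)c2c(c1)[C@H](C(=O)O)[C@@H](c1ccc(O)c(OC)c1)O2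
F5 | step 1 | (2S)-N-acryloylbornane-10,2-sultam | C=CC(=O)N1[C@H]2C[C@@H]3CC[C@@]2(CS1(=O)=O)C3(C)C
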